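**Plan**
- Retrosynthesis: cut O1–C8a (aryl ether of ring C, fluoride displacement), then C3–O and C2–C3 in one operation (diazoketone, an O–H donor, formaldehyde), then C4–C4a (aryl metal plus ring B arylacetic Weinreb amide) and the two aryl–prenyl bonds.
- Enabling feature: C3 carries an oxygen, the ring B aryl and the C4 carbonyl bound to ring A. This is the substitution pattern of an aryl acyl carbene carbon after it has taken up an O–H donor and a one-carbon electrophile (C2).
- Forward: ring A is diprenylated and silylated, joined to the ring B acetamide as a deoxybenzoin and diazotised. The three-component coupling gives an open chain, and ring C is closed last.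
- Stereochemistry: the only stereocenter, quaternary C3 (R), comes from the chiral phosphoric acid of step 7 and is not touched afterwards.
- Protection: triisopropylsilyl (TIPS) on all three phenols, removed by fluoride so the prenyl groups and the tertiary carbinol never see acid. The C3 oxygen enters as a 4-methoxybenzyl (PMB) ether.

Key step: step 7

Assumption: which antipode of the phosphoric acid gives (R) at C3 cannot be predicted for this substrate class; it is chosen by trial so that the drawn configuration is formed.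

Abbreviations: prenyl = 3-methylbut-2-en-1-yl; TIPS = triisopropylsilyl; PMB = 4-methoxybenzyl.

**Step 1**
Reactants: 1 4-bromo-3-fluorophenol; 2 prenyl bromide
Product: 3 4-bromo-3-fluoro-2,6-diprenylphenol
Conditions: NaH (2.2 equiv), toluene, 0 °C; 2 (2.2 equiv), rt
Reagents that add atoms: prenyl bromide 2, CC(C)=CCBr
Why: Ortho C-alkylation of a phenoxide: the aggregated sodium phenoxide in a non-polar solvent should be allylated at carbon next to oxygen and not at oxygen, the para position is blocked by bromine, and after tautomerisation of the dienone the second ortho position reacts in the same way.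

**Step 2**
Reactants: 3 4-bromo-3-fluoro-2,6-diprenylphenol
Product: 4 (4-bromo-3-fluoro-2,6-diprenylphenoxy)triisopropylsilane
Conditions: TIPSOTf, 2,6-lutidine, CH2Cl2, 0 °C
Reagents that add atoms: triisopropylsilyl trifluoromethanesulfonate, CC(C)[Si](OS(=O)(=O)C(F)(F)F)(C(C)C)C(C)C
Why: Silyl ether formation on a hindered phenol with a silyl triflate; the TIPS ether flanked by two prenyl groups should withstand organolithium, amidine base and alkoxide and still be cleaved by fluoride.

**Step 3**
Reactants: 5 2,4-dihydroxyphenylacetic acid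
Product: 7 2-(2,4-dihydroxyphenyl)-N-methoxy-N-methylacetamide, via 1-hydroxybenzotriazole ester 6 (not isolated)
Conditions: N-(3-dimethylaminopropyl)-N'-ethylcarbodiimide hydrochloride (EDC·HCl), 1-hydroxybenzotriazole, MeNHOMe·HCl, N-methylmorpholine, DMF, 0 °C to rt
Reagents that add atoms: N,O-dimethylhydroxylamine hydrochloride, CNOC.Cl
Why: Carbodiimide amide coupling through active ester 6, in which the amine is acylated in preference to the free phenols.

**Step 4**
Reactants: 7 2-(2,4-dihydroxyphenyl)-N-methoxy-N-methylacetamide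
Product: 8 2-[2,4-bis(triisopropylsilyloxy)phenyl]-N-methoxy-N-methylacetamide
Conditions: TIPSCl (2.4 equiv), imidazole, DMF, rt
Reagents that add atoms: triisopropylsilyl chloride, CC(C)[Si](Cl)(C(C)C)C(C)C
Why: Silylation of both phenols with silyl chloride and imidazole; the amide is inert, and TIPS is chosen over smaller silyl groups to resist DBU in step 6 and the alkoxide in step 8.

**Step 5**
Reactants: 4 (4-bromo-3-fluoro-2,6-diprenylphenoxy)triisopropylsilane; 8 2-[2,4-bis(triisopropylsilyloxy)phenyl]-N-methoxy-N-methylacetamide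
Product: 12 2-[2,4-bis(triisopropylsilyloxy)phenyl]-1-[2-fluoro-3,5-diprenyl-4-(triisopropylsilyloxy)phenyl]ethan-1-one (the deoxybenzoin), via aryllithium 9 (not isolated), via arylmagnesium bromide 10 (not isolated), via magnesium hemiaminal 11 (not isolated)
Conditions: n-BuLi, THF, −78 °C; MgBr2·OEt2, −78 °C; 8, −78 to 0 °C; cold 0.5 M HCl
Reagents that add atoms: none
Why: Weinreb ketone synthesis: bromine–lithium exchange at −78 °C keeps the ortho-fluoroaryllithium below the temperature of LiF loss, transmetalation to the less basic Grignard reagent 10 lets addition outrun deprotonation of the benzylic CH2 of 8, and chelate 11 prevents a second addition until work-up.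

**Step 6**
Reactants: 12 the deoxybenzoin
Product: 13 2-[2,4-bis(triisopropylsilyloxy)phenyl]-2-diazo-1-[2-fluoro-3,5-diprenyl-4-(triisopropylsilyloxy)phenyl]ethan-1-one
Conditions: 4-acetamidobenzenesulfonyl azide, DBU, MeCN/THF, 0 °C to rt
Reagents that add atoms: 4-acetamidobenzenesulfonyl azide, CC(=O)Nc1ccc(cc1)S(=O)(=O)N=[N+]=[N-]
Why: Regitz diazo transfer: the enolate of the benzyl aryl ketone attacks the terminal azide nitrogen and the triazene collapses to the diazoketone and the sulfonamide, a standard reaction of deoxybenzoins.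

**Step 7**
Reactants: 13 the diazoketone; 14 4-methoxybenzyl alcohol; 15 formaldehyde
Product: 17 (R)-2-[2,4-bis(triisopropylsilyloxy)phenyl]-1-[2-fluoro-3,5-diprenyl-4-(triisopropylsilyloxy)phenyl]-3-hydroxy-2-[(4-methoxyphenyl)methoxy]propan-1-one, via enol 16 (not isolated)
Conditions: Rh2(OAc)4 (2 mol %), 3,3'-bis(2,4,6-triisopropylphenyl)-1,1'-binaphthyl-2,2'-diyl hydrogen phosphate (10 mol %, used as whichever enantiomer delivers (R)-17), 14 (1.3 equiv), monomeric CH2O (2 equiv, CH2Cl2 solution from cracked paraformaldehyde), 4 Å molecular sieves, CH2Cl2, −20 °C, 13 added over 2 h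
Reagents that add atoms: 4-methoxybenzyl alcohol 14, COc1ccc(CO)cc1; formaldehyde 15, C=O
Why: Proposed new method: Rh2(OAc)4 releases nitrogen from 13 to give a carbene bound to the dirhodium core, the O–H of 14 adds to it as a protic oxonium ylide, a proton shift to the carbonyl oxygen liberates (Z)-enol 16, and this enol, hydrogen-bonded through its OH to the phosphoryl oxygen of the binaphthyl phosphoric acid while the P–OH activates formaldehyde, adds through C3 to form C2–C3 before it can ketonise. The closest known reaction type is the three-component coupling of aryl diazo carbonyl compounds, alcohols and aldehydes or imines under Rh2(OAc)4 and a chiral phosphoric acid; a diaryl diazoketone paired with formaldehyde is the part without precedent. No ring is closed, since the primary hydroxyl and the aryl fluoride do not react under these neutral conditions. The new quaternary stereocenter C3 is set by the chiral pocket of the acid, which presents one face of the planar enol to the achiral electrophile, and should be (R). The step needs chemoselectivity of the carbene for O–H insertion (trisubstituted prenyl olefins are poor partners for a donor–acceptor carbene and the ortho fluorine cannot trap it) and regioselectivity for bond formation at C3, which the ether oxygen secures: with water the intermediate would be an ene-diol that could also react through the carbon next to ring A. The benzyl ether also keeps the tertiary oxygen out of the ring closure of step 8.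

**Step 8**
Reactants: 17 the (R)-hydroxy ketone
Product: 19 (R)-3-[2,4-bis(triisopropylsilyloxy)phenyl]-3-[(4-methoxyphenyl)methoxy]-6,8-diprenyl-7-(triisopropylsilyloxy)-2,3-dihydro-4H-chromen-4-one, via potassium alkoxide 18 (not isolated)
Conditions: KN(SiMe3)2 (1.05 equiv), THF, −78 to 0 °C
Reagents that add atoms: none
Why: Intramolecular nucleophilic aromatic substitution through a Meisenheimer intermediate: the primary alkoxide attacks the fluorine-bearing carbon ortho to the ketone in a 6-exo closure, the blocked tertiary oxygen cannot give a five-membered benzofuranone, and C3 is not involved.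

**Step 9**
Reactants: 19 the PMB-protected chromanone
Product: 20 (R)-3-[2,4-bis(triisopropylsilyloxy)phenyl]-3-hydroxy-6,8-diprenyl-7-(triisopropylsilyloxy)-2,3-dihydro-4H-chromen-4-one
Conditions: DDQ (1.5 equiv), CH2Cl2/pH 7 phosphate buffer, 0 °C
Reagents that add atoms: none
Why: Oxidative cleavage of a PMB ether by DDQ (hydride abstraction, then hydrolysis of the hemiacetal): the anisyl ring is the most electron-rich site, the silylated phenols cannot form quinone methides, ring A is deactivated by the ketone, and the C3–O bond is not broken, so the configuration is kept.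

**Step 10**
Reactants: 20 the tris-TIPS tertiary alcohol
Product: 21 (R)-3-(2,4-dihydroxyphenyl)-3,7-dihydroxy-6,8-diprenyl-2,3-dihydro-4H-chromen-4-one (CNP0211715.1)
Conditions: Bu4NF (3.3 equiv), AcOH (3.3 equiv), THF, 0 °C
Reagents that add atoms: none
Why: Fluoride cleavage of three aryl silyl ethers, buffered with acetic acid so that neither the tertiary alpha-ketol nor the ortho-prenyl phenols meet strong base or acid; quaternary C3 cannot epimerise.

**Compound list**
1 | 4-bromo-3-fluorophenol | Oc1ccc(Br)c(F)c1 | starting material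
2 | prenyl bromide (1-bromo-3-methylbut-2-ene) | CC(C)=CCBr | starting material
3 | 4-bromo-3-fluoro-2,6-diprenylphenol | CC(C)=CCc1cc(Br)c(F)c(CC=C(C)C)c1O | intermediate
4 | (4-bromo-3-fluoro-2,6-diprenylphenoxy)triisopropylsilane | CC(C)=CCc1cc(Br)c(F)c(CC=C(C)C)c1O[Si](C(C)C)(C(C)C)C(C)C | intermediate
5 | 2,4-dihydroxyphenylacetic acid | OC(=O)Cc1ccc(O)cc1O | starting material
6 | benzotriazol-1-yl 2-(2,4-dihydroxyphenyl)acetate | O=C(Cc1ccc(O)cc1O)On1nnc2ccccc12 | intermediate
7 | 2-(2,4-dihydroxyphenyl)-N-methoxy-N-methylacetamide | CON(C)C(=O)Cc1ccc(O)cc1O | intermediate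
8 | 2-[2,4-bis(triisopropylsilyloxy)phenyl]-N-methoxy-N-methylacetamide | CON(C)C(=O)Cc1ccc(O[Si](C(C)C)(C(C)C)C(C)C)cc1O[Si](C(C)C)(C(C)C)C(C)C | intermediate
9 | [2-fluoro-3,5-diprenyl-4-(triisopropylsilyloxy)phenyl]lithium | [Li]c1cc(CC=C(C)C)c(O[Si](C(C)C)(C(C)C)C(C)C)c(CC=C(C)C)c1F | intermediate
10 | [2-fluoro-3,5-diprenyl-4-(triisopropylsilyloxy)phenyl]magnesium bromide | Br[Mg]c1cc(CC=C(C)C)c(O[Si](C(C)C)(C(C)C)C(C)C)c(CC=C(C)C)c1F | intermediate
11 | bromomagnesium alkoxide of the N-methoxy-N-methyl hemiaminal formed from 10 and 8 | CON(C)C(Cc1ccc(O[Si](C(C)C)(C(C)C)C(C)C)cc1O[Si](C(C)C)(C(C)C)C(C)C)(O[Mg]Br)c1cc(CC=C(C)C)c(O[Si](C(C)C)(C(C)C)C(C)C)c(CC=C(C)C)c1F | intermediate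
12 | 2-[2,4-bis(triisopropylsilyloxy)phenyl]-1-[2-fluoro-3,5-diprenyl-4-(triisopropylsilyloxy)phenyl]ethan-1-one | O=C(Cc1ccc(O[Si](C(C)C)(C(C)C)C(C)C)cc1O[Si](C(C)C)(C(C)C)C(C)C)c1cc(CC=C(C)C)c(O[Si](C(C)C)(C(C)C)C(C)C)c(CC=C(C)C)c1F | intermediate
13 | 2-[2,4-bis(triisopropylsilyloxy)phenyl]-2-diazo-1-[2-fluoro-3,5-diprenyl-4-(triisopropylsilyloxy)phenyl]ethan-1-one | [N-]=[N+]=C(c1ccc(O[Si](C(C)C)(C(C)C)C(C)C)cc1O[Si](C(C)C)(C(C)C)C(C)C)C(=O)c1cc(CC=C(C)C)c(O[Si](C(C)C)(C(C)C)C(C)C)c(CC=C(C)C)c1F | intermediate
14 | 4-methoxybenzyl alcohol | COc1ccc(CO)cc1 | starting material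
15 | formaldehyde | C=O | starting material
16 | (Z)-2-[2,4-bis(triisopropylsilyloxy)phenyl]-1-[2-fluoro-3,5-diprenyl-4-(triisopropylsilyloxy)phenyl]-2-[(4-methoxyphenyl)methoxy]ethen-1-ol | O/C(=C(\OCc1ccc(OC)cc1)c1ccc(O[Si](C(C)C)(C(C)C)C(C)C)cc1O[Si](C(C)C)(C(C)C)C(C)C)c1cc(CC=C(C)C)c(O[Si](C(C)C)(C(C)C)C(C)C)c(CC=C(C)C)c1F | intermediate
17 | (R)-2-[2,4-bis(triisopropylsilyloxy)phenyl]-1-[2-fluoro-3,5-diprenyl-4-(triisopropylsilyloxy)phenyl]-3-hydroxy-2-[(4-methoxyphenyl)methoxy]propan-1-one | OC[C@](OCc1ccc(OC)cc1)(c1ccc(O[Si](C(C)C)(C(C)C)C(C)C)cc1O[Si](C(C)C)(C(C)C)C(C)C)C(=O)c1cc(CC=C(C)C)c(O[Si](C(C)C)(C(C)C)C(C)C)c(CC=C(C)C)c1F | intermediate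
18 | potassium alkoxide of 17 (primary oxygen) | [K+].[O-]C[C@](OCc1ccc(OC)cc1)(c1ccc(O[Si](C(C)C)(C(C)C)C(C)C)cc1O[Si](C(C)C)(C(C)C)C(C)C)C(=O)c1cc(CC=C(C)C)c(O[Si](C(C)C)(C(C)C)C(C)C)c(CC=C(C)C)c1F | intermediate
19 | (R)-3-[2,4-bis(triisopropylsilyloxy)phenyl]-3-[(4-methoxyphenyl)methoxy]-6,8-diprenyl-7-(triisopropylsilyloxy)-2,3-dihydro-4H-chromen-4-one | CC(C)=CCc1cc2c(c(CC=C(C)C)c1O[Si](C(C)C)(C(C)C)C(C)C)OC[C@](OCc1ccc(OC)cc1)(c1ccc(O[Si](C(C)C)(C(C)C)C(C)C)cc1O[Si](C(C)C)(C(C)C)C(C)C)C2=O | intermediate
20 | (R)-3-[2,4-bis(triisopropylsilyloxy)phenyl]-3-hydroxy-6,8-diprenyl-7-(triisopropylsilyloxy)-2,3-dihydro-4H-chromen-4-one | CC(C)=CCc1cc2c(c(CC=C(C)C)c1O[Si](C(C)C)(C(C)C)C(C)C)OC[C@](O)(c1ccc(O[Si](C(C)C)(C(C)C)C(C)C)cc1O[Si](C(C)C)(C(C)C)C(C)C)C2=O | intermediate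
21 | (R)-3-(2,4-dihydroxyphenyl)-3,7-dihydroxy-6,8-diprenyl-2,3-dihydro-4H-chromen-4-one (CNP0211715.1) | CC(C)=CCc1cc2c(c(CC=C(C)C)c1O)OC[C@](O)(c1ccc(O)cc1O)C2=O | target

**Step count**
Total: 10 steps. Longest linear sequence: 8 steps (1, 2, 5, 6, 7, 8, 9, 10 from phenol 1; the ring B branch 3, 4, 5–10 is equally long).

**Steps most likely to fail**

Step 7 (the new method). Three processes threaten it:
- The oxonium ylide or enol 16 may ketonise before the aldol step, giving plain O–H insertion.
- The carbene may insert into the O–H of the hemiformal that 14 forms with formaldehyde, and not into the alcohol itself.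
- Face discrimination may be weak because formaldehyde is small.

The fallback makes the same two bonds one after the other by known reactions. Setting out from diazoketone 13, Rh2(OAc)4-catalysed O–H insertion of 14 without formaldehyde should give the racemic 2-aryl-2-(4-methoxybenzyloxy) ketone F1. LiN(SiMe3)2 and Me3SiCl in THF at −78 °C should give, through the chelated lithium enolate, the (Z)-trimethylsilyl enol ether F2. A Mukaiyama-type hydroxymethylation of F2 with aqueous formaldehyde under Sc(OTf)3 and C2-symmetric 6,6'-bis(1-hydroxy-2,2-dimethylpropyl)-2,2'-bipyridine (one enantiomer, whichever gives the (R) ketone) in dimethoxyethane/water should then set C3 and return to the route at 17.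

Step 8. Retro-aldol loss of formaldehyde from alkoxide 18, with re-addition eroding the enantiomeric purity, or silyl transfer from the ortho oxygen of ring B to the alkoxide, may compete with a slow attack on the electron-rich fluoroarene.

The fallback closes ring C while C3 still bears hydrogen and brings in the C3 oxygen last. From deoxybenzoin 12, paraformaldehyde and K2CO3 in DMF should give the racemic hydroxymethyl ketone F3. In the same flask F3 displaces fluoride to give the racemic isoflavanone F4; retro-aldol is harmless at this stage. KN(SiMe3)2 in THF at −78 °C gives the potassium enolate F5. Enolate hydroxylation with an enantiopure (8,8-dichlorocamphorylsulfonyl)oxaziridine, known for enolates of 2-substituted tetralones and chromanones, should deliver tertiary alcohol 20, the antipode of the reagent being chosen for (R). Steps 6 to 9 are bypassed.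

Step 1. O-alkylation of the phenoxide and stalling after the first C-alkylation may dominate over double ortho C-prenylation.

The fallback fixes the two positions by halogenation first. From 1, N-iodosuccinimide (2.2 equiv) with catalytic TsOH in MeCN should give 4-bromo-3-fluoro-2,6-diiodophenol F6. A twofold Stille coupling of F6 with tributyl(3-methylbut-2-en-1-yl)stannane under Pd(PPh3)4 in DMF at 80 °C should return to the route at 3, because zerovalent palladium inserts into the C–I bonds far faster than into C–Br.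

**Further compounds**
F1 | step 7 | racemic 2-[2,4-bis(triisopropylsilyloxy)phenyl]-1-[2-fluoro-3,5-diprenyl-4-(triisopropylsilyloxy)phenyl]-2-[(4-methoxyphenyl)methoxy]ethan-1-one | O=C(C(OCc1ccc(OC)cc1)c1ccc(O[Si](C(C)C)(C(C)C)C(C)C)cc1O[Si](C(C)C)(C(C)C)C(C)C)c1cc(CC=C(C)C)c(O[Si](C(C)C)(C(C)C)C(C)C)c(CC=C(C)C)c1F
F2 | step 7 | (Z)-trimethylsilyl enol ether of F1 | C[Si](C)(C)O/C(=C(\OCc1ccc(OC)cc1)c1ccc(O[Si](C(C)C)(C(C)C)C(C)C)cc1O[Si](C(C)C)(C(C)C)C(C)C)c1cc(CC=C(C)C)c(O[Si](C(C)C)(C(C)C)C(C)C)c(CC=C(C)C)c1F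
F3 | step 8 | racemic 2-[2,4-bis(triisopropylsilyloxy)phenyl]-1-[2-fluoro-3,5-diprenyl-4-(triisopropylsilyloxy)phenyl]-3-hydroxypropan-1-one | OCC(c1ccc(O[Si](C(C)C)(C(C)C)C(C)C)cc1O[Si](C(C)C)(C(C)C)C(C)C)C(=O)c1cc(CC=C(C)C)c(O[Si](C(C)C)(C(C)C)C(C)C)c(CC=C(C)C)c1F
F4 | step 8 | racemic 3-[2,4-bis(triisopropylsilyloxy)phenyl]-6,8-diprenyl-7-(triisopropylsilyloxy)-2,3-dihydro-4H-chromen-4-one | CC(C)=CCc1cc2c(c(CC=C(C)C)c1O[Si](C(C)C)(C(C)C)C(C)C)OCC(c1ccc(O[Si](C(C)C)(C(C)C)C(C)C)cc1O[Si](C(C)C)(C(C)C)C(C)C)C2=O
F5 | step 8 | potassium enolate of F4 | [K+].[O-]C1=C(c2ccc(O[Si](C(C)C)(C(C)C)C(C)C)cc2O[Si](C(C)C)(C(C)C)C(C)C)COc2c1cc(CC=C(C)C)c(O[Si](C(C)C)(C(C)C)C(C)C)c2CC=C(C)C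
F6 | step 1 | 4-bromo-3-fluoro-2,6-diiodophenol | Oc1c(I)cc(Br)c(F)c1I
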